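**Strategy.** The plan cuts ring A (the benzo ring of the chromene) at two adjacent bonds: C6–C(=O) to the aroyl carbon and C7–O. Both form at once when 3-(methoxymethoxy)benzoic acid adds across 3,5-bis(methoxymethoxy)benzyne, released from an ortho-silylaryl triflate. O-Arylation followed by O-to-C acyl shift places the ketone on C6, the crowded carbon between the C5 and C7 oxygens, which is the feature exploited. The precursor is a phloroglucinol core carrying two acetal ethers, a trimethylsilyl group and a neighbouring triflate. Acetal removal, C-prenylation (C8) and a prenal-based pyran annulation (O1, C2–C4) finish the target.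

Key step: step 5

Remark: ring A is the benzo ring of the 2H-chromene (C4a, C5 to C8, C8a); because tetraol 12 has two equivalent ortho hydroxyls, the oxygen introduced in step 5 is counted as the C7 oxygen of the target.

**Step 1**
Reactants: 1 phloroglucinol (benzene-1,3,5-triol)
Product: 2 3,5-bis(methoxymethoxy)phenol
Conditions: MOMCl (2.1 equiv), i-Pr2NEt (2.5 equiv), CH2Cl2/DMF, 0 °C to rt; chromatography
Reagents that add atoms: chloromethyl methyl ether (MOMCl), COCCl
Why: Williamson-type O-alkylation with the hard α-chloro ether stays on oxygen, and two equivalents should make the bis-ether the main member of a separable statistical set whose mono-ether can be resubmitted.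

**Step 2**
Reactants: 2 3,5-bis(methoxymethoxy)phenol
Product: 3 2-bromo-3,5-bis(methoxymethoxy)phenol
Conditions: NBS (1.0 equiv), CH2Cl2, −78 °C to 0 °C
Reagents that add atoms: N-bromosuccinimide, O=C1CCC(=O)N1Br
Why: Electrophilic aromatic bromination of the triply activated ring should go to one of the two equivalent positions ortho to the hydroxyl, which are less hindered than the position flanked by both acetal ethers, and one equivalent at low temperature limits dibromination.

**Step 3**
Reactants: 3 2-bromo-3,5-bis(methoxymethoxy)phenol
Product: 6 3,5-bis(methoxymethoxy)-2-(trimethylsilyl)phenyl trifluoromethanesulfonate, via trimethylsilyl ether 4 (not isolated), via lithium phenolate 5 (not isolated)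
Conditions: HMDS, THF, 70 °C, then evaporate; n-BuLi, THF, −78 °C to rt; Tf2O, −78 °C
Reagents that add atoms: hexamethyldisilazane, C[Si](C)(C)N[Si](C)(C)C; trifluoromethanesulfonic anhydride, O=S(=O)(OS(=O)(=O)C(F)(F)F)C(F)(F)F
Why: O-Silylation, bromine–lithium exchange and retro-Brook 1,3-O-to-C silyl shift give the ortho-silyl phenolate, which is triflated in the same flask, the standard entry to ortho-silylaryl triflates and one that aryl acetal ethers tolerate at low temperature.

**Step 4**
Reactants: 7 3-hydroxybenzoic acid
Product: 9 3-(methoxymethoxy)benzoic acid, via methoxymethyl ester 8 (not isolated)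
Conditions: MOMCl (2.4 equiv), i-Pr2NEt, CH2Cl2, 0 °C to rt; then LiOH, THF/MeOH/H2O, rt; cold 1 M HCl to pH 4
Reagents that add atoms: chloromethyl methyl ether (MOMCl), COCCl; lithium hydroxide (hydroxide oxygen of the acid), [Li+].[OH-]
Why: Double O-alkylation followed by saponification of the far more labile acyloxymethyl ester frees the acid while the base-stable phenolic acetal ether stays in place.

**Step 5**
Reactants: 6 3,5-bis(methoxymethoxy)-2-(trimethylsilyl)phenyl trifluoromethanesulfonate; 9 3-(methoxymethoxy)benzoic acid
Product: 11 (2-hydroxy-4,6-bis(methoxymethoxy)phenyl)(3-(methoxymethoxy)phenyl)methanone, via 3,5-bis(methoxymethoxy)benzyne 10 (not isolated)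
Conditions: 9 (1.0 equiv), 6 (1.5 equiv), CsF (4 equiv), THF, 125 °C, sealed tube
Reagents that add atoms: none
Why: Fluoride attacks silicon and the neighbouring triflate leaves to give aryne 10; the caesium carboxylate of 9 adds through oxygen to the aryne carbon remote from the adjacent acetal ether (future C7), and the aryl anion left on the carbon beside that ether (future C6) attacks the ester carbonyl through a four-membered alkoxide that opens to the ortho-acyl phenoxide. The closest known reaction type is the formal insertion of arynes into the C–O bond of carboxylic acids, in mechanism an anionic Fries-type O-to-C acyl shift. No ring is kept, since the four-membered alkoxide is only a transient, and no stereocentre is formed. The step needs regioselective addition to an unsymmetrical aryne, which the inductively withdrawing acetal oxygen next to the triple bond secures by stabilising negative charge on the adjacent carbon, so that the nucleophile enters at the distal carbon. It also needs acyl transfer to outrun protonation of the aryl anion, which THF (no acidic C–H) and the proximity of the ester carbonyl favour. The product phenol is chelated to the new ketone and hindered by it, which should protect it from arylation by excess aryne.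

**Step 6**
Reactants: 11 (2-hydroxy-4,6-bis(methoxymethoxy)phenyl)(3-(methoxymethoxy)phenyl)methanone
Product: 12 (3-hydroxyphenyl)(2,4,6-trihydroxyphenyl)methanone
Conditions: 3 M HCl (aq), MeOH, 50 °C
Reagents that add atoms: none
Why: Acid-catalysed acetal exchange with methanol removes all three methoxymethyl ethers while the diaryl ketone is inert, and doing so before any alkene is present keeps acid away from the prenyl and chromene units.

**Step 7**
Reactants: 12 (3-hydroxyphenyl)(2,4,6-trihydroxyphenyl)methanone; 13 prenyl bromide (1-bromo-3-methylbut-2-ene)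
Product: 14 (3-hydroxyphenyl)[2,4,6-trihydroxy-3-(3-methylbut-2-en-1-yl)phenyl]methanone
Conditions: 13 (1.0 equiv, slow addition), DBU (1.1 equiv), THF, 0 °C to rt
Reagents that add atoms: none
Why: The mono-anion of the acylphloroglucinol, far more acidic than the isolated 3′-phenol, is a soft ambident nucleophile that undergoes direct C-allylation (SN2) at one of its two equivalent ring carbons, and one equivalent of bromide limits a second alkylation.

**Step 8**
Reactants: 14 (3-hydroxyphenyl)[2,4,6-trihydroxy-3-(3-methylbut-2-en-1-yl)phenyl]methanone; 15 3-methylbut-2-enal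
Product: 17 (5,7-dihydroxy-2,2-dimethyl-8-(3-methylbut-2-en-1-yl)-2H-chromen-6-yl)(3-hydroxyphenyl)methanone, via ortho-quinone methide 16 (not isolated)
Conditions: 15 (2 equiv), ethylenediammonium diacetate (20 mol %), toluene, 110 °C
Reagents that add atoms: none
Why: Iminium-mediated Knoevenagel-type condensation at the only free ring carbon gives quinone methide 16, whose oxa-6π electrocyclisation forms the 2,2-dimethyl-2H-pyran, and expulsion of the amine by the most acidic, non-chelated para phenoxide should place the dienone carbonyl on the oxygen para to the ketone, so that closure there leaves the aroyl group between two hydroxyls.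

**Compound list**
1 | phloroglucinol | Oc1cc(O)cc(O)c1 | starting material
2 | 3,5-bis(methoxymethoxy)phenol | COCOc1cc(O)cc(OCOC)c1 | intermediate
3 | 2-bromo-3,5-bis(methoxymethoxy)phenol | COCOc1cc(O)c(Br)c(OCOC)c1 | intermediate
4 | [2-bromo-3,5-bis(methoxymethoxy)phenoxy]trimethylsilane | COCOc1cc(O[Si](C)(C)C)c(Br)c(OCOC)c1 | intermediate
5 | lithium 3,5-bis(methoxymethoxy)-2-(trimethylsilyl)phenolate | [Li+].[O-]c1cc(OCOC)cc(OCOC)c1[Si](C)(C)C | intermediate
6 | 3,5-bis(methoxymethoxy)-2-(trimethylsilyl)phenyl trifluoromethanesulfonate | COCOc1cc(OCOC)c([Si](C)(C)C)c(OS(=O)(=O)C(F)(F)F)c1 | intermediate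
7 | 3-hydroxybenzoic acid | O=C(O)c1cccc(O)c1 | starting material
8 | methoxymethyl 3-(methoxymethoxy)benzoate | COCOC(=O)c1cccc(OCOC)c1 | intermediate
9 | 3-(methoxymethoxy)benzoic acid | COCOc1cccc(C(=O)O)c1 | intermediate
10 | 3,5-bis(methoxymethoxy)benzyne | COCOC1=CC(OCOC)=CC#C1 | intermediate
11 | (2-hydroxy-4,6-bis(methoxymethoxy)phenyl)(3-(methoxymethoxy)phenyl)methanone | COCOc1cc(O)c(C(=O)c2cccc(OCOC)c2)c(OCOC)c1 | intermediate
12 | (3-hydroxyphenyl)(2,4,6-trihydroxyphenyl)methanone | O=C(c1cccc(O)c1)c1c(O)cc(O)cc1O | intermediate
13 | prenyl bromide | CC(C)=CCBr | starting material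
14 | (3-hydroxyphenyl)[2,4,6-trihydroxy-3-(3-methylbut-2-en-1-yl)phenyl]methanone | CC(C)=CCc1c(O)cc(O)c(C(=O)c2cccc(O)c2)c1O | intermediate
15 | 3-methylbut-2-enal | CC(C)=CC=O | starting material
16 | 3,5-dihydroxy-4-(3-hydroxybenzoyl)-6-(3-methylbut-2-enylidene)-2-(3-methylbut-2-en-1-yl)cyclohexa-2,4-dien-1-one (ortho-quinone methide) | O=C1C(CC=C(C)C)=C(O)C(C(=O)c2cccc(O)c2)=C(O)C1=CC=C(C)C | intermediate
17 | (5,7-dihydroxy-2,2-dimethyl-8-(3-methylbut-2-en-1-yl)-2H-chromen-6-yl)(3-hydroxyphenyl)methanone | CC(C)=CCc1c(O)c(C(=O)c2cccc(O)c2)c(O)c2c1OC(C)(C)C=C2 | target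

**Total step count:** 8
**Longest linear sequence:** 7 (steps 1, 2, 3, 5, 6, 7, 8)

**Steps most likely to fail**

Step 5. The aryl anion may be protonated before the acyl shift, so that the reaction stops at the aryl ester. The carboxylate may also add with the reverse orientation, or the product phenoxide may be arylated by excess aryne. The fallback is a stepwise version that fixes the anion site by a halogen. It sets out from 3 and 9. Carbodiimide esterification (DCC, cat. DMAP, CH2Cl2) should give 2-bromo-3,5-bis(methoxymethoxy)phenyl 3-(methoxymethoxy)benzoate F1. Bromine–lithium exchange (n-BuLi, THF, −100 °C to −78 °C) then generates the aryllithium on the carbon between the ester oxygen and the acetal ether, and an anionic Fries shift gives the phenoxide of the ketone. The fallback returns to the route at 11.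

Step 8. The electrocyclisation may close onto an ortho hydroxyl instead of the para hydroxyl, giving the chromene with the aroyl group next to the ring oxygen. The fallback blocks the competing oxygen and sets out from 11.
- O-Prenylation with 13 (K2CO3, acetone, reflux) gives [2,4-bis(methoxymethoxy)-6-(3-methylbut-2-en-1-yloxy)phenyl][3-(methoxymethoxy)phenyl]methanone F2.
- Claisen rearrangement followed by Cope rearrangement (N,N-diethylaniline, 200 °C) moves the prenyl group to the carbon para to that oxygen, giving [6-hydroxy-2,4-bis(methoxymethoxy)-3-(3-methylbut-2-en-1-yl)phenyl][3-(methoxymethoxy)phenyl]methanone F3.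
- Allyl bromide with K2CO3 in DMF caps the free phenol as [6-(allyloxy)-2,4-bis(methoxymethoxy)-3-(3-methylbut-2-en-1-yl)phenyl][3-(methoxymethoxy)phenyl]methanone F4.
- HCl in MeOH at rt removes the acetal ethers to give [6-(allyloxy)-2,4-dihydroxy-3-(3-methylbut-2-en-1-yl)phenyl](3-hydroxyphenyl)methanone F5.
- Annulation with 15 under the conditions of step 8 can now close only through the para hydroxyl, because the single free ring carbon lies between it and the allyl ether. The product is [5-(allyloxy)-7-hydroxy-2,2-dimethyl-8-(3-methylbut-2-en-1-yl)-2H-chromen-6-yl](3-hydroxyphenyl)methanone F6.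
- Deallylation with Pd(PPh3)4 and morpholine in THF at rt returns to the route at 17.

Step 7. A second C-prenylation, geminal dialkylation with loss of aromaticity, or O-alkylation may erode the mono-C-prenyl product. The fallback inverts the order so that only one ring carbon is left for the alkylation, and sets out from 12. Annulation with 15 (1 equiv, ethylenediammonium diacetate, toluene, 110 °C) gives (5,7-dihydroxy-2,2-dimethyl-2H-chromen-6-yl)(3-hydroxyphenyl)methanone F7. C-Prenylation with 13 and DBU in THF at the single free carbon C8 then returns to the route at 17.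

**Further compounds**
F1 | step 5 | 2-bromo-3,5-bis(methoxymethoxy)phenyl 3-(methoxymethoxy)benzoate | COCOc1cc(OC(=O)c2cccc(OCOC)c2)c(Br)c(OCOC)c1
F2 | step 8 | [2,4-bis(methoxymethoxy)-6-(3-methylbut-2-en-1-yloxy)phenyl][3-(methoxymethoxy)phenyl]methanone | COCOc1cc(OCC=C(C)C)c(C(=O)c2cccc(OCOC)c2)c(OCOC)c1
F3 | step 8 | [6-hydroxy-2,4-bis(methoxymethoxy)-3-(3-methylbut-2-en-1-yl)phenyl][3-(methoxymethoxy)phenyl]methanone | COCOc1cc(O)c(C(=O)c2cccc(OCOC)c2)c(OCOC)c1CC=C(C)C
F4 | step 8 | [6-(allyloxy)-2,4-bis(methoxymethoxy)-3-(3-methylbut-2-en-1-yl)phenyl][3-(methoxymethoxy)phenyl]methanone | COCOc1cc(OCC=C)c(C(=O)c2cccc(OCOC)c2)c(OCOC)c1CC=C(C)C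
F5 | step 8 | [6-(allyloxy)-2,4-dihydroxy-3-(3-methylbut-2-en-1-yl)phenyl](3-hydroxyphenyl)methanone | C=CCOc1cc(O)c(CC=C(C)C)c(O)c1C(=O)c1cccc(O)c1
F6 | step 8 | [5-(allyloxy)-7-hydroxy-2,2-dimethyl-8-(3-methylbut-2-en-1-yl)-2H-chromen-6-yl](3-hydroxyphenyl)methanone | CC(C)=CCc1c(O)c(C(=O)c2cccc(O)c2)c(OCC=C)c2c1OC(C)(C)C=C2
F7 | step 7 | (5,7-dihydroxy-2,2-dimethyl-2H-chromen-6-yl)(3-hydroxyphenyl)methanone | O=C(c1cccc(O)c1)c1c(O)cc2OC(C)(C)C=Cc2c1O
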